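(All runs are calculated on assumed constants; noise was put on by code.)

**Two falling rates.** Neither capture in the south-east flask can keep its starting rate, for each spends its own nucleophile. I took the first nucleophile to turn substrate into target and the second to turn it into other capture product.

all flasks: substrate 0.20 M
- south-east: first nucleophile 0.22 M; second nucleophile 0.60 M; capture agent 0.010 M; the very flask that is asked about, followed so far
- south-west: first nucleophile 0.22 M; second nucleophile 1.2 M; capture agent 0.010 M; run made earlier
- flask: first nucleophile 0.220 M; second nucleophile 0.600 M; capture agent 0.0100 M; time 12 d

- south-east (time / h: other capture product / %, target / %, substrate / %): 4.00: 70.2, 27.3, 0; 8.00: 70.4, 27.0, 1.0; 15.0: 70.2, 26.8, 0; 30.0: 70.1, 27.0, 0; 48.0: 70.5, 27.9, 0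
- south-west (time / d: other capture product / %, target / %, substrate / %): 0.625: 82.4, 15.2, 0.6; 1.25: 82.8, 15.2, 0; 2.50: 82.2, 15.2, 0; 4.00: 81.9, 14.6, 0; 8.00: 81.8, 14.7, 0

(standard deviation of a reading: 0.5 percentage points)

- ratio of other capture product to target at 12 min
- ratio of other capture product to target at 6.0 h
- ratio of other capture product to target at 12 d
- which of other capture product and target there is more of at 12 d

- the earlier runs were read with a standard deviation of 0.5 percentage points
- a reading or a percentage of target counts all its forms, free or not

**Rates compared.** I reckoned with rates, not amounts. I expected the rate of other capture product over the rate of target to follow the charge of second nucleophile over the charge of first, so I carried a read selectivity factor, which I define as the ratio of other capture product to target read after the substrate is gone, divided by that charge quotient.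

Each rate then falls with the fraction of its nucleophile left. Counting just the products read at 30.0 h, I reckoned that the south-east flask had kept about 0.766 of its second nucleophile and about 0.755 of its first. Their quotient, the accumulated change in the rate ratio by this reckoning, is 1.02, so the two slowings nearly cancel, and I assumed that the ratio read could stand for the rate ratio.

**The factor.** The readings of the south-east run give a mean ratio of 2.58. Dividing by the charge quotient gives a read selectivity factor of 0.947. The south-west run reads a little higher, at 1.01.

With substrate read at 0% by 4.00 h, I committed to about 2.58 at 12 min, 6.0 h and 12 d, with other capture product ahead.

**The forecast.** The forecast gave 2.85, 2.58 and 2.6 with other capture product ahead, holding that “the products look kinetic and effectively irreversible”; its early figure stands above mine.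

**The result.** The flask gave 3.03, 2.59 and 2.59. At 12 d, other capture product led with 70.1% against 27.1% of target.

    substrate ⇌ open intermediate (K = 0.0540, k = 6.20 × 10⁻⁴ s⁻¹)
    target ⇌ isomer of the product (K = 0.740, k = 0.00290 s⁻¹)
    open intermediate + capture agent → trapped intermediate (k = 0.0360 M⁻¹ s⁻¹)
    crystals ⇌ target, rate k4*(cs4 - [target]) while solid is left; crystals form when [target] > cs4 (solubility = 7.50 mM, k = 0.120 s⁻¹)
    second nucleophile + open intermediate → other capture product (k = 0.630 M⁻¹ s⁻¹)
    first nucleophile + open intermediate → target (k = 0.750 M⁻¹ s⁻¹)

**Hidden forms.** The two capture steps give 0.840 at equal charges, below the read selectivity factor of 0.947, so my assumption did not hold: the read factor carries more than rates. In this flask, part of the reason is the path from target to isomer of the product, for without it the ratio at 12 d reads 2.35 against 2.59. The low solubility of target acts the other way, for without it that ratio reads 4.08. For the neighbour flask charged with 0.15 M of second nucleophile, 0.947 times its charge quotient gives 0.646, and that flask stands at 0.635 at 12 d.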